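All runs are calculated with constants of no real substance; scatter was added.

The charges of the eta and zeta flasks, which turn Sub into Prd, stand at 3.33 to one, but the Prd made by the first reading, at 4.4 min, stands at 2.80 to one. The eta flask has therefore turned a smaller fraction of its charge, 8.07% against 9.61% in the zeta flask. This pair gives 0.854, give or take 0.102 from the scatter of the two readings. This is the charge exponent, the reaction order in Sub: the logarithm of the ratio of Prd made at one early time over the logarithm of the ratio of charges. The reckoning here commits to it for the exponent asked, since delta's charge lies between these two.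

| setting | delta | zeta | eta | alpha |
|---|---|---|---|---|
| Sub | 300 mM | 180 mM | 600 mM | 300 mM |
| Prd |  |  |  | 90.0 mM |
| time |  |  |  | 100 min |

| delta run: time / min | delta run: [Prd] / mM | zeta run: time / min | zeta run: [Prd] / mM | eta run: time / min | eta run: [Prd] / mM |
|---|---|---|---|---|---|
| 4.4 | 29.9 | 4.4 | 17.3 | 4.4 | 48.4 |
| 13 | 63.7 | 13 | 46.0 | 13 | 104.0 |
| 26 | 98.0 | 26 | 68.5 | 26 | 148.1 |
| 41 | 115.8 | 41 | 81.8 | 41 | 180.5 |
| 58 | 127.8 | 58 | 91.4 | 58 | 191.3 |
| 78 | 137.6 | 78 | 101.5 | 78 | 200.0 |
| 100 | 144.7 | 100 | 100.2 | 100 | 207.7 |

(readings scatter by 2 mM)

- Overall: Sub -> Prd.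
- Constant volume, constant temperature.
- Readings of a species count what is bound in complexes too.
- An order is taken over about fifteen percent of the charge, up and down.
- A share of Prd counts the Prd that was charged too.

* the exponent of [Sub] in the starting rate at the charge of the delta run (at the point where two percent of the Sub have become Prd) (one fixed amount of Prd, the same in the runs compared)
* Prd in the alpha run at 100 min, as a share of the Sub charged

The next flask, alpha, keeps delta's Sub and adds Prd at 30.0% of that charge, so that the Sub is unchanged and any change in what is made belongs to Prd. The delta flask at 26 min and the eta flask at 13 min hold nearly equal Prd, 98.0 mM and 104.0 mM, but over the next stretch the eta flask gains 3.39 mM min⁻¹ and the delta flask 1.19 mM min⁻¹. These two flasks were charged differently, with 300 mM and 600 mM of Sub, so the comparison shows that the amount of Prd does not by itself set the rate, but it cannot show whether Prd brakes the reaction. As an assumption, then, the reckoning here gives Prd no brake and lets alpha make what delta made by 100 min, 48.2% of the charge, for 78.2% in all.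

The forecast takes an exponent of 0.65, from 0.5 to 0.85, on the ground that “Early yields give an order” near it, and a share of 74%, from 62% to 80%. The reckoning here stands higher on both.

The flask gives an exponent of 0.90 and, in alpha, a share of 77.2%, from this mechanism:

    2 Sub ⇌ Sub2, settled at all times (0.3510 M⁻¹)
    Sub → Prd (0.01572 min⁻¹)
    Sub → Prd (0.01332 min⁻¹)
    2 Sub → G (0.1410 M⁻¹ min⁻¹)

Alpha has thus made 47.2% of its charge, against 48.2% in delta. A fit in which Prd decays forecasts 47.7% for alpha, lower than the flask gives, with a residual of 7.4 in units of the scatter. Put on the rates where two percent of delta's Sub have turned, the exponent 0.854 gives eta over delta as 1.81, against a simulated 1.8, and takes delta's 7.0 mM min⁻¹ to 4.49 mM min⁻¹ for zeta, against a simulated 4.3 mM min⁻¹.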